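**Plan**

- Bonds cut, from the target backwards: C2–C1' (aryl to chromone), O1–C2 and C2–C3 (C2 comes from CS2), C6–prenyl (moved from oxygen by a para-Claisen–Cope shift), C4a–C5 of ring A (key step), C4–C4a (polyanion acylation), C3–C1'' (acetate dianion onto C1 of geraniol (1)).
- Enabling feature: ring A is a phloroglucinol (oxygens on C5, C7, C8a) acylated at C4a by C4. This is the Claisen-mode folding product of a 3,5,7-triketo ester: ester C1 becomes C5, C3 becomes C7, C5 becomes C8a, C6 becomes C4a and the C7 ketone becomes C4.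
- Forward order: side chain from geraniol, then the triketo ester, then ring A (step 7), prenyl onto ring A, ring C with CS2, ring B by C–S cross-coupling, and global deprotection.
- Stereochemistry: both centres come from the Sharpless epoxidation of geraniol with L-(+)-tartrate. C2'' keeps its epoxide oxygen (S); C3'' is inverted by anti hydrolysis (R). The diol is carried as an acetonide.

Key step: step 7

Assumption: LiN(iPr)2, Mg(OMe)2 in MeOH and methyl 3,5-dioxohexanoate are used as purchased, and polycarbonyl compounds are drawn as keto tautomers although they are largely enolised.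

Abbreviation: Diox = (4S,5R)-2,2,5-trimethyl-5-(4-methylpent-3-en-1-yl)-1,3-dioxolan-4-yl.

**Route**

Step 1
Reactants: 1 geraniol
Product: 2 (2S,3S)-2,3-epoxygeraniol
Conditions: Ti(OiPr)4 (5 mol%), L-(+)-diethyl tartrate (6 mol%), t-BuOOH, 4 Å MS, CH2Cl2, −20 °C
Reagents that add atoms: tert-butyl hydroperoxide, CC(C)(C)OO
Why: Katsuki–Sharpless asymmetric epoxidation: the titanium tartrate complex binds the allylic hydroxyl so only the 2,3-alkene reacts, and L-(+)-tartrate delivers oxygen to the face that gives the (2S,3S) epoxide, fixing C2 (kept to the end) and C3 (inverted in step 2).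

Step 2
Reactants: 2 (2S,3S)-2,3-epoxygeraniol
Product: 3 (2S,3R)-3,7-dimethyloct-6-ene-1,2,3-triol
Conditions: HClO4 (3% aq., cat.), THF, 0 °C → rt
Reagents that add atoms: water, O
Why: Acid-catalysed epoxide hydrolysis: water attacks the protonated epoxide at the tertiary C3 anti to the breaking C–O bond (borderline SN2), so C3 is inverted to R while the C2–O bond and its S configuration are untouched, and the remote 6,7-alkene cannot reach C3 in a Markovnikov sense.

Step 3
Reactants: 3 (2S,3R)-3,7-dimethyloct-6-ene-1,2,3-triol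
Product: 4 (2S,3R)-2,3-dihydroxy-3,7-dimethyloct-6-en-1-yl 4-methylbenzenesulfonate
Conditions: TsCl (1.05 equiv), Et3N, Bu2SnO (2 mol%), CH2Cl2, 0 °C → rt
Reagents that add atoms: p-toluenesulfonyl chloride, Cc1ccc(cc1)S(Cl)(=O)=O
Why: Tin-catalysed regioselective sulfonylation: the stannylene acetal of the 1,2-diol activates the primary oxygen, and the tertiary hydroxyl is inert.

Step 4
Reactants: 4 (2S,3R)-2,3-dihydroxy-3,7-dimethyloct-6-en-1-yl 4-methylbenzenesulfonate; 5 acetic acid
Product: 8 (5S)-5-[(2R)-2-hydroxy-6-methylhept-5-en-2-yl]oxolan-2-one, via hydroxy epoxide 6 (not isolated), via dihydroxy acid 7 (not isolated)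
Conditions: 5 (5 equiv), LiN(iPr)2 (10 equiv), THF–DMPU, 0 °C; then 4, 0 → 45 °C; 1 M HCl; TsOH (cat.), CH2Cl2, rt
Reagents that add atoms: none
Why: Williamson closure of the C2 alkoxide on the primary tosylate gives the terminal epoxide without touching a stereocentre, the acetic acid dianion opens it at the CH2 terminus (SN2) and acidification lactonises the γ-hydroxy acid; a Payne shift of the tertiary alkoxide is reversible and only returns the same epoxide, so neither centre can scramble.

Step 5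
Reactants: 8 (5S)-5-[(2R)-2-hydroxy-6-methylhept-5-en-2-yl]oxolan-2-one
Product: 9 methyl 3-Diox-propanoate
Conditions: Me2C(OMe)2, MeOH, camphorsulfonic acid (cat.), rt; Et3N quench
Reagents that add atoms: 2,2-dimethoxypropane, COC(C)(C)OC; methanol, CO
Why: Acid-catalysed methanolysis of the γ-lactone is pulled forward because the freed secondary/tertiary diol is trapped at once as its acetonide (transketalisation), a known way to open hydroxy lactones to acetonide methyl esters; no stereocentre is involved.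

Step 6
Reactants: 9 methyl 3-Diox-propanoate; 10 methyl 3,5-dioxohexanoate
Product: 11 methyl 3,5,7-trioxo-9-Diox-nonanoate
Conditions: 10 (2.2 equiv), LiN(iPr)2 (6.6 equiv), THF, −78 → 0 °C; then 9, −78 → 0 °C; aq. NH4Cl
Reagents that add atoms: none
Why: Claisen-type terminal acylation of a β-polycarbonyl polyanion: the trianion reacts only at its most basic terminal carbanion (C6 of the dioxohexanoate) with the ester carbonyl of 9, and the excess trianion takes up the proton released by the more acidic product.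

Step 7
Reactants: 11 methyl 3,5,7-trioxo-9-Diox-nonanoate
Product: 12 3-Diox-1-(2,4,6-trihydroxyphenyl)propan-1-one
Conditions: Mg(OMe)2 (4 equiv), MeOH, rt → 60 °C; cold 0.5 M HCl to pH 4
Reagents that add atoms: none
Why: Mg(OMe)2 turns the triketo ester into a magnesium bis(enolate) chelate that folds the chain; C6, flanked by the C5 and C7 carbonyls, adds to the ester carbonyl C1, methoxide leaves, and the 2-acylcyclohexane-1,3,5-trione enolises irreversibly to the phloroglucinol, so the C6–C1 bond (flavone C4a–C5) is the only skeletal bond made. The closest known reaction is the Claisen-mode (Dieckmann-type) cyclisation of 3,5,7-triketo esters and of the related 6-acylmethyl-4-hydroxy-2-pyranones to acylphloroglucinols under magnesium methoxide. Ring A closes in a 6-(enolexo)-exo-trig mode. No stereocentre is formed, and the two dioxolane centres carry no acidic hydrogen and stay untouched. The step needs the Claisen mode to beat the aldol mode (C2 onto the C7 ketone, which would give a resorcylate) and retro-Claisen chain cleavage; magnesium ties the C7 oxygen into a chelated enolate of low electrophilicity, anhydrous methoxide in methanol keeps C1 as a methyl ester and not an unreactive carboxylate, and aromatisation makes the acylation irreversible.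

Step 8
Reactants: 12 3-Diox-1-(2,4,6-trihydroxyphenyl)propan-1-one
Product: 13 3-Diox-1-[2-hydroxy-4,6-bis(methoxymethoxy)phenyl]propan-1-one
Conditions: MOMCl (2.2 equiv), iPr2NEt, CH2Cl2, 0 °C → rt
Reagents that add atoms: chloromethyl methyl ether, COCCl
Why: Williamson etherification: the para hydroxyl and one ortho hydroxyl are alkylated while the second ortho hydroxyl, hydrogen-bonded to the ketone, stays free, as with 2,4,6-trihydroxyacetophenone.

Step 9
Reactants: 13 3-Diox-1-[2-hydroxy-4,6-bis(methoxymethoxy)phenyl]propan-1-one; 14 prenyl bromide (1-bromo-3-methylbut-2-ene)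
Product: 15 3-Diox-1-[2,4-bis(methoxymethoxy)-6-(3-methylbut-2-en-1-yloxy)phenyl]propan-1-one
Conditions: 14 (1.5 equiv), K2CO3, acetone, reflux
Reagents that add atoms: none
Why: Williamson O-alkylation (SN2) of the chelated phenoxide with the allylic bromide under carbonate, a base too weak to enolise the ketone.

Step 10
Reactants: 15 3-Diox-1-[2,4-bis(methoxymethoxy)-6-(3-methylbut-2-en-1-yloxy)phenyl]propan-1-one
Product: 17 3-Diox-1-[6-hydroxy-2,4-bis(methoxymethoxy)-3-(3-methylbut-2-en-1-yl)phenyl]propan-1-one, via ortho-dienone 16 (not isolated)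
Conditions: PhNEt2, 200 °C, sealed tube, Ar
Reagents that add atoms: none
Why: Para-Claisen–Cope cascade: a [3,3] shift of the prenyl ether to the free ortho carbon gives a congested dienone whose 1,1-dimethylallyl group moves on by a Cope [3,3] shift to the para carbon between the two MOM ethers, and tautomerisation there leaves a normal prenyl group para to the only free hydroxyl, that is at the future C6.

Step 11
Reactants: 17 3-Diox-1-[6-hydroxy-2,4-bis(methoxymethoxy)-3-(3-methylbut-2-en-1-yl)phenyl]propan-1-one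
Product: 20 3-(Diox-methyl)-5,7-bis(methoxymethoxy)-6-(3-methylbut-2-en-1-yl)-2-(methylsulfanyl)-4H-chromen-4-one, via keto dithioate 18 (not isolated), via chromene-2-thione 19 (not isolated)
Conditions: KOtBu (3.5 equiv), CS2, THF, 0 °C → rt; then MeI, rt
Reagents that add atoms: carbon disulfide, S=C=S; iodomethane, CI
Why: Known CS2 annulation of 2-hydroxyaryl ketones: the ketone enolate adds to CS2, the phenoxide closes onto the dithiocarboxylate with loss of hydrosulfide to the 4-hydroxy-2H-chromene-2-thione, and soft S-methylation fixes the chromone form with a 2-methylsulfanyl group, so that O1–C2 and C2–C3 of ring C are made here through the one free hydroxyl.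

Step 12
Reactants: 21 4-bromoresorcinol
Product: 22 1-bromo-2,4-bis(methoxymethoxy)benzene
Conditions: MOMCl (2.5 equiv), iPr2NEt, CH2Cl2, 0 °C → rt
Reagents that add atoms: chloromethyl methyl ether, COCCl
Why: Williamson etherification of both phenols.

Step 13
Reactants: 22 1-bromo-2,4-bis(methoxymethoxy)benzene
Product: 25 [2,4-bis(methoxymethoxy)phenyl]boronic acid, via aryllithium 23 (not isolated), via lithium aryl borate 24 (not isolated)
Conditions: n-BuLi, THF, −78 °C; B(OiPr)3, −78 °C → rt; aq. NH4Cl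
Reagents that add atoms: triisopropyl borate, CC(C)OB(OC(C)C)OC(C)C; water, O
Why: Bromine–lithium exchange is faster than ortho-lithiation at −78 °C, the aryllithium is trapped by the borate (borylation), and mild hydrolysis leaves the MOM ethers intact.

Step 14
Reactants: 20 3-(Diox-methyl)-5,7-bis(methoxymethoxy)-6-(3-methylbut-2-en-1-yl)-2-(methylsulfanyl)-4H-chromen-4-one; 25 [2,4-bis(methoxymethoxy)phenyl]boronic acid
Product: 26 2-[2,4-bis(methoxymethoxy)phenyl]-3-(Diox-methyl)-5,7-bis(methoxymethoxy)-6-(3-methylbut-2-en-1-yl)-4H-chromen-4-one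
Conditions: Pd2(dba)3 (5 mol%), P(2-furyl)3 (20 mol%), Cu(O2C-2-C4H3S) (2.5 equiv), 25 (2 equiv), THF, 55 °C
Reagents that add atoms: none
Why: Liebeskind–Srogl coupling: zerovalent palladium inserts into the C–S bond of the vinylogous thioester, and the monovalent copper thiophene-2-carboxylate binds the thiolate and passes the aryl group from boron to palladium without added base, which spares the electron-rich boronic acid from protodeboronation and tolerates both alkenes.

Step 15
Reactants: 26 2-[2,4-bis(methoxymethoxy)phenyl]-3-(Diox-methyl)-5,7-bis(methoxymethoxy)-6-(3-methylbut-2-en-1-yl)-4H-chromen-4-one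
Product: 27 2-(2,4-dihydroxyphenyl)-3-[(2S,3R)-2,3-dihydroxy-3,7-dimethyloct-6-en-1-yl]-5,7-dihydroxy-6-(3-methylbut-2-en-1-yl)-4H-chromen-4-one
Conditions: 3 M aq. HCl, MeOH, rt → 40 °C, stopped at full conversion
Reagents that add atoms: none
Why: Acid-catalysed acetal solvolysis of the four aryl MOM ethers and of the acetonide; short contact with dilute acid at moderate temperature, as used for prenylated flavonoids, should spare the prenyl group and the side-chain alkene, and no stereocentre is touched.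

**Compound list**

1 | geraniol, (2E)-3,7-dimethylocta-2,6-dien-1-ol | CC(C)=CCC/C(C)=C/CO | starting material
2 | [(2S,3S)-3-methyl-3-(4-methylpent-3-en-1-yl)oxiran-2-yl]methanol | CC(C)=CCC[C@]1(C)O[C@H]1CO | intermediate
3 | (2S,3R)-3,7-dimethyloct-6-ene-1,2,3-triol | CC(C)=CCC[C@@](C)(O)[C@@H](O)CO | intermediate
4 | (2S,3R)-2,3-dihydroxy-3,7-dimethyloct-6-en-1-yl 4-methylbenzenesulfonate | CC(C)=CCC[C@@](C)(O)[C@@H](O)COS(=O)(=O)c1ccc(C)cc1 | intermediate
5 | acetic acid | CC(=O)O | starting material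
6 | (2R)-6-methyl-2-[(2S)-oxiran-2-yl]hept-5-en-2-ol (not isolated) | CC(C)=CCC[C@@](C)(O)[C@@H]1CO1 | intermediate
7 | (4S,5R)-4,5-dihydroxy-5,9-dimethyldec-8-enoic acid (not isolated) | CC(C)=CCC[C@@](C)(O)[C@@H](O)CCC(=O)O | intermediate
8 | (5S)-5-[(2R)-2-hydroxy-6-methylhept-5-en-2-yl]oxolan-2-one | CC(C)=CCC[C@@](C)(O)[C@@H]1CCC(=O)O1 | intermediate
9 | methyl 3-[(4S,5R)-2,2,5-trimethyl-5-(4-methylpent-3-en-1-yl)-1,3-dioxolan-4-yl]propanoate | CC(C)=CCC[C@@](C)(OC(C)(C)O1)[C@@H]1CCC(=O)OC | intermediate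
10 | methyl 3,5-dioxohexanoate | COC(=O)CC(=O)CC(C)=O | starting material
11 | methyl 3,5,7-trioxo-9-[(4S,5R)-2,2,5-trimethyl-5-(4-methylpent-3-en-1-yl)-1,3-dioxolan-4-yl]nonanoate | CC(C)=CCC[C@@](C)(OC(C)(C)O1)[C@@H]1CCC(=O)CC(=O)CC(=O)CC(=O)OC | intermediate
12 | 1-(2,4,6-trihydroxyphenyl)-3-[(4S,5R)-2,2,5-trimethyl-5-(4-methylpent-3-en-1-yl)-1,3-dioxolan-4-yl]propan-1-one | CC(C)=CCC[C@@](C)(OC(C)(C)O1)[C@@H]1CCC(=O)c2c(O)cc(O)cc2O | intermediate
13 | 1-[2-hydroxy-4,6-bis(methoxymethoxy)phenyl]-3-[(4S,5R)-2,2,5-trimethyl-5-(4-methylpent-3-en-1-yl)-1,3-dioxolan-4-yl]propan-1-one | CC(C)=CCC[C@@](C)(OC(C)(C)O1)[C@@H]1CCC(=O)c2c(O)cc(OCOC)cc2OCOC | intermediate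
14 | prenyl bromide, 1-bromo-3-methylbut-2-ene | CC(C)=CCBr | starting material
15 | 1-[2,4-bis(methoxymethoxy)-6-(3-methylbut-2-en-1-yloxy)phenyl]-3-[(4S,5R)-2,2,5-trimethyl-5-(4-methylpent-3-en-1-yl)-1,3-dioxolan-4-yl]propan-1-one | CC(C)=CCC[C@@](C)(OC(C)(C)O1)[C@@H]1CCC(=O)c2c(OCC=C(C)C)cc(OCOC)cc2OCOC | intermediate
16 | 3,5-bis(methoxymethoxy)-6-(2-methylbut-3-en-2-yl)-2-{3-[(4S,5R)-2,2,5-trimethyl-5-(4-methylpent-3-en-1-yl)-1,3-dioxolan-4-yl]propanoyl}cyclohexa-2,4-dien-1-one (not isolated; ring sp3 centre undefined) | CC(C)=CCC[C@@](C)(OC(C)(C)O1)[C@@H]1CCC(=O)C2=C(OCOC)C=C(OCOC)C(C(C)(C)C=C)C2=O | intermediate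
17 | 1-[6-hydroxy-2,4-bis(methoxymethoxy)-3-(3-methylbut-2-en-1-yl)phenyl]-3-[(4S,5R)-2,2,5-trimethyl-5-(4-methylpent-3-en-1-yl)-1,3-dioxolan-4-yl]propan-1-one | CC(C)=CCC[C@@](C)(OC(C)(C)O1)[C@@H]1CCC(=O)c2c(O)cc(OCOC)c(CC=C(C)C)c2OCOC | intermediate
18 | 3-[6-hydroxy-2,4-bis(methoxymethoxy)-3-(3-methylbut-2-en-1-yl)phenyl]-3-oxo-2-{[(4S,5R)-2,2,5-trimethyl-5-(4-methylpent-3-en-1-yl)-1,3-dioxolan-4-yl]methyl}propanedithioic acid (not isolated; present as its potassium salt, α-centre undefined) | CC(C)=CCC[C@@](C)(OC(C)(C)O1)[C@@H]1CC(C(=S)S)C(=O)c2c(O)cc(OCOC)c(CC=C(C)C)c2OCOC | intermediate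
19 | 4-hydroxy-5,7-bis(methoxymethoxy)-6-(3-methylbut-2-en-1-yl)-3-{[(4S,5R)-2,2,5-trimethyl-5-(4-methylpent-3-en-1-yl)-1,3-dioxolan-4-yl]methyl}-2H-chromene-2-thione (not isolated) | CC(C)=CCC[C@@](C)(OC(C)(C)O1)[C@@H]1CC2=C(O)c3c(OCOC)c(CC=C(C)C)c(OCOC)cc3OC2=S | intermediate
20 | 5,7-bis(methoxymethoxy)-6-(3-methylbut-2-en-1-yl)-2-(methylsulfanyl)-3-{[(4S,5R)-2,2,5-trimethyl-5-(4-methylpent-3-en-1-yl)-1,3-dioxolan-4-yl]methyl}-4H-chromen-4-one | CC(C)=CCC[C@@](C)(OC(C)(C)O1)[C@@H]1Cc2c(SC)oc3cc(OCOC)c(CC=C(C)C)c(OCOC)c3c2=O | intermediate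
21 | 4-bromoresorcinol, 4-bromobenzene-1,3-diol | Oc1ccc(Br)c(O)c1 | starting material
22 | 1-bromo-2,4-bis(methoxymethoxy)benzene | COCOc1ccc(Br)c(OCOC)c1 | intermediate
23 | [2,4-bis(methoxymethoxy)phenyl]lithium (not isolated) | [Li]c1ccc(OCOC)cc1OCOC | intermediate
24 | lithium [2,4-bis(methoxymethoxy)phenyl]tri(propan-2-yloxy)borate (not isolated) | [Li+].CC(C)O[B-](OC(C)C)(OC(C)C)c1ccc(OCOC)cc1OCOC | intermediate
25 | [2,4-bis(methoxymethoxy)phenyl]boronic acid | COCOc1ccc(B(O)O)c(OCOC)c1 | intermediate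
26 | 2-[2,4-bis(methoxymethoxy)phenyl]-5,7-bis(methoxymethoxy)-6-(3-methylbut-2-en-1-yl)-3-{[(4S,5R)-2,2,5-trimethyl-5-(4-methylpent-3-en-1-yl)-1,3-dioxolan-4-yl]methyl}-4H-chromen-4-one | CC(C)=CCC[C@@](C)(OC(C)(C)O1)[C@@H]1Cc2c(-c4ccc(OCOC)cc4OCOC)oc3cc(OCOC)c(CC=C(C)C)c(OCOC)c3c2=O | intermediate
27 | 2-(2,4-dihydroxyphenyl)-3-[(2S,3R)-2,3-dihydroxy-3,7-dimethyloct-6-en-1-yl]-5,7-dihydroxy-6-(3-methylbut-2-en-1-yl)-4H-chromen-4-one | CC(C)=CCC[C@@](C)(O)[C@@H](O)Cc1c(-c2ccc(O)cc2O)oc2cc(O)c(CC=C(C)C)c(O)c2c1=O | target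

**Step count**

Total: 15 steps. Longest linear sequence: 13 steps (steps 1–11, 14, 15, from geraniol); the boronic acid branch is 2 steps (12, 13).

**Steps most likely to fail**

Step 7. The folded chain may close in the aldol sense (C2 onto the C7 ketone) or be cut by methoxide in a retro-Claisen cleavage, so that ring A forms as a resorcylate or not at all. The fallback sets out from ester 9 and comes back at 13, building ring A from an existing arene instead. Phloroglucinol with MOMCl and iPr2NEt should give 1,3,5-tris(methoxymethoxy)benzene F3. Lithiation between two MOM ethers (n-BuLi, THF, 0 °C) and addition to 9 at −78 °C should stop at the twisted, doubly ortho-substituted ketone 1-[2,4,6-tris(methoxymethoxy)phenyl]-3-Diox-propan-1-one F4. Chelation-assisted methanolysis of one ortho MOM ether (pyridinium p-toluenesulfonate, MeOH) then gives 13, since the freed hydroxyl hydrogen-bonds to the ketone and shields the second ortho ether.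

Step 14. Transmetalation may be slow at a C–S carbon flanked by the C3 side chain and facing an ortho-substituted aryl partner, while the boronic acid is lost by protodeboronation or homocoupling. The fallback sets out from 17 and comes back at target 27 by a Baker–Venkataraman sequence. Aryllithium 23 quenched with CO2 gives 2,4-bis(methoxymethoxy)benzoic acid F5. Esterification of the phenol of 17 (EDC, DMAP, CH2Cl2) gives 2-(3-Diox-propanoyl)-3,5-bis(methoxymethoxy)-4-(3-methylbut-2-en-1-yl)phenyl 2,4-bis(methoxymethoxy)benzoate F6. LiN(SiMe3)2 in THF moves the aroyl group to the ketone α-carbon to give the 2-substituted 1,3-diketone 1-[2,4-bis(methoxymethoxy)phenyl]-3-[6-hydroxy-2,4-bis(methoxymethoxy)-3-(3-methylbut-2-en-1-yl)phenyl]-2-(Diox-methyl)propane-1,3-dione F7. Methanolic HCl then brings about cyclodehydration to the flavone together with loss of the MOM ethers and the acetonide, giving 27.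

Step 6. Proton transfer from the enolisable ester or from the product to the trianion, self-condensation of the trianion, or a second addition to the new ketone may erode the acylation. The fallback sets out from lactone 8 and comes back at 11 with a non-enolising, chelating acyl donor. AlMe3 with MeNH(OMe)·HCl (CH2Cl2, 0 °C → rt) opens the lactone to (4S,5R)-4,5-dihydroxy-N-methoxy-N,5,9-trimethyldec-8-enamide F1. 2-Methoxypropene with pyridinium p-toluenesulfonate gives N-methoxy-N-methyl-3-Diox-propanamide F2. F2 with about 1.3 equiv of the trianion of 10 (THF, −78 → 0 °C) should hold as a chelated tetrahedral adduct until the quench, which releases 11.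

**Further compounds**

F1 | step 6 | (4S,5R)-4,5-dihydroxy-N-methoxy-N,5,9-trimethyldec-8-enamide | CC(C)=CCC[C@@](C)(O)[C@@H](O)CCC(=O)N(C)OC
F2 | step 6 | N-methoxy-N-methyl-3-[(4S,5R)-2,2,5-trimethyl-5-(4-methylpent-3-en-1-yl)-1,3-dioxolan-4-yl]propanamide | CC(C)=CCC[C@@](C)(OC(C)(C)O1)[C@@H]1CCC(=O)N(C)OC
F3 | step 7 | 1,3,5-tris(methoxymethoxy)benzene | COCOc1cc(OCOC)cc(OCOC)c1
F4 | step 7 | 1-[2,4,6-tris(methoxymethoxy)phenyl]-3-[(4S,5R)-2,2,5-trimethyl-5-(4-methylpent-3-en-1-yl)-1,3-dioxolan-4-yl]propan-1-one | CC(C)=CCC[C@@](C)(OC(C)(C)O1)[C@@H]1CCC(=O)c2c(OCOC)cc(OCOC)cc2OCOC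
F5 | step 14 | 2,4-bis(methoxymethoxy)benzoic acid | COCOc1ccc(C(=O)O)c(OCOC)c1
F6 | step 14 | 3,5-bis(methoxymethoxy)-4-(3-methylbut-2-en-1-yl)-2-{3-[(4S,5R)-2,2,5-trimethyl-5-(4-methylpent-3-en-1-yl)-1,3-dioxolan-4-yl]propanoyl}phenyl 2,4-bis(methoxymethoxy)benzoate | CC(C)=CCC[C@@](C)(OC(C)(C)O1)[C@@H]1CCC(=O)c2c(OC(=O)c3ccc(OCOC)cc3OCOC)cc(OCOC)c(CC=C(C)C)c2OCOC
F7 | step 14 | 1-[2,4-bis(methoxymethoxy)phenyl]-3-[6-hydroxy-2,4-bis(methoxymethoxy)-3-(3-methylbut-2-en-1-yl)phenyl]-2-{[(4S,5R)-2,2,5-trimethyl-5-(4-methylpent-3-en-1-yl)-1,3-dioxolan-4-yl]methyl}propane-1,3-dione | CC(C)=CCC[C@@](C)(OC(C)(C)O1)[C@@H]1CC(C(=O)c3ccc(OCOC)cc3OCOC)C(=O)c2c(O)cc(OCOC)c(CC=C(C)C)c2OCOC
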